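**Retrosynthetic overview**
- Ring A (the pyran) is closed last, by 6-endo hydroalkoxylation of a hydroxy enynone; the enynone comes from a Sonogashira union of a ring B enol triflate with the side-chain enyne.
- Ring B is closed first, as a cyclohexane-1,3-dione, by enolate O-to-C acyl transfer inside an alpha-acetyl gamma-lactone.
- Key C6–C7 bond: (1-ethoxyethenyl)magnesium bromide, an acetyl anion equivalent, adds under chelate control to the C7 methyl ketone, joining two carbonyl carbons and setting C7.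
- C8 comes from dimethyl (R)-malate and C8a from its Fráter–Seebach hydroxymethylation.
- Side chain: C4' and C5' from L-isoleucine, C3' by chelate-controlled MeMgBr addition to an ynone, the E alkene by hydroxyl-directed reduction of a diyne.

Assumption: isochromene numbering is used for the bicycle (C1H2, O2, C3 carrying the side chain, C4a=C5, C6=O, C7, C8, C8a) and primed numbers for the side chain; the target is 7S,8R,8aS,3'R,4'S,5'S with a 1'E alkene.

**Route**

Step 1
Reactants: 1 L-isoleucine
Product: 2 (2S,3S)-2-hydroxy-3-methylpentanoic acid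
Conditions: NaNO2, 1 M H2SO4, H2O, 0 °C → rt
Reagents that add atoms: water, O
Why: Diazotisation–hydrolysis of an alpha-amino acid goes with net retention (double inversion through the alpha-lactone), so C2 and C3 of isoleucine become C4' and C5' unchanged.

Step 2
Reactants: 2 (2S,3S)-2-hydroxy-3-methylpentanoic acid
Product: 3 (2S,3S)-2-hydroxy-N-methoxy-N,3-dimethylpentanamide
Conditions: MeNH(OMe)·HCl, DCC, HOBt (cat.), N-methylmorpholine, CH2Cl2, 0 °C → rt
Reagents that add atoms: N,O-dimethylhydroxylamine hydrochloride, CNOC.Cl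
Why: Carbodiimide amide coupling gives the Weinreb amide; the amine outcompetes the hindered secondary hydroxyl and the active ester does not epimerise an alpha-hydroxy acid.

Step 3
Reactants: 3 (2S,3S)-2-hydroxy-N-methoxy-N,3-dimethylpentanamide; 4 1,4-bis(trimethylsilyl)buta-1,3-diyne
Product: 6 (6S,7S)-6-hydroxy-7-methyl-1-(trimethylsilyl)nona-1,3-diyn-5-one, via lithium 4-(trimethylsilyl)buta-1,3-diyn-1-ide 5 (not isolated)
Conditions: 4 (2.2 equiv), MeLi·LiBr (2.2 equiv), THF, rt; then 3, −78 → −20 °C; aq. NH4Cl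
Reagents that add atoms: none
Why: Weinreb ketone synthesis: the acetylide from monodesilylation of 4 adds once because the chelated tetrahedral intermediate survives to work-up; the first equivalent only deprotonates the hydroxyl and no stereocentre is touched.

Step 4
Reactants: 6 (6S,7S)-6-hydroxy-7-methyl-1-(trimethylsilyl)nona-1,3-diyn-5-one
Product: 7 (5R,6S,7S)-5,7-dimethyl-1-(trimethylsilyl)nona-1,3-diyne-5,6-diol
Conditions: MeMgBr (3 equiv), Et2O/CH2Cl2, −78 °C; aq. NH4Cl
Reagents that add atoms: methylmagnesium bromide, C[Mg]Br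
Why: Cram chelate-controlled Grignard addition: magnesium bridges the alkoxide and the ynone oxygen, so methyl enters anti to the sec-butyl group and sets the tertiary carbinol as 5R (C3'); 1,2-addition dominates for an ynone at −78 °C.

Step 5
Reactants: 7 (5R,6S,7S)-5,7-dimethyl-1-(trimethylsilyl)nona-1,3-diyne-5,6-diol
Product: 9 (3E,5R,6S,7S)-5,7-dimethylnon-3-en-1-yne-5,6-diol, via C-silyl enyne diol 8 (not isolated)
Conditions: NaAlH2(OCH2CH2OCH3)2, THF, 0 °C → rt; then MeOH, K2CO3, rt
Reagents that add atoms: none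
Why: Hydroxyl-directed trans-hydroalumination of the propargylic alkyne (the 2,4-diyn-1-ol to E-2-en-4-yn-1-ol reduction) gives only the E alkene and spares the distal silylalkyne, which basic methanol then protodesilylates.

Step 6
Reactants: 10 dimethyl (2R)-2-hydroxybutanedioate
Product: 12 methyl (3S,4R)-4-hydroxy-5-oxooxolane-3-carboxylate, via aldol diol diester 11 (not isolated)
Conditions: LiN(iPr)2 (2.2 equiv), THF, −78 → −20 °C; CH2O (gas), −78 °C; aq. NH4Cl; then TsOH (cat.), CH2Cl2, rt
Reagents that add atoms: formaldehyde, C=O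
Why: Fráter–Seebach reaction: the chelated alkoxide enolate is attacked anti to the C2 ester (the known (S)-malate alkylation gives 2S,3R, so the R ester gives 2R,3S), which sets C8a; the new primary hydroxyl then lactonises onto the alpha-hydroxy ester.

Step 7
Reactants: 12 methyl (3S,4R)-4-hydroxy-5-oxooxolane-3-carboxylate
Product: 13 methyl (2S,3R)-3-hydroxy-2-(hydroxymethyl)-4-[methoxy(methyl)amino]-4-oxobutanoate
Conditions: AlMe3 (3 equiv), MeNH(OMe), CH2Cl2, 0 °C
Reagents that add atoms: N,O-dimethylhydroxylamine, CNOC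
Why: Weinreb aminolysis with Me2AlN(OMe)Me opens the alpha-oxygenated gamma-lactone at 0 °C faster than it attacks the acyclic methyl ester, which differentiates the two carboxyl carbons.

Step 8
Reactants: 13 methyl (2S,3R)-3-hydroxy-2-(hydroxymethyl)-4-[methoxy(methyl)amino]-4-oxobutanoate
Product: 14 methyl (2S,3R)-3-hydroxy-2-(hydroxymethyl)-4-oxopentanoate
Conditions: MeMgBr (4 equiv), THF, −30 → 0 °C; aq. NH4Cl
Reagents that add atoms: methylmagnesium bromide, C[Mg]Br
Why: Weinreb ketone synthesis: the N-methoxy-N-methyl amide takes up MeMgBr through the chelated tetrahedral intermediate faster than the methyl ester below 0 °C, giving the methyl ketone (in equilibrium with its five-membered hemiketal) without touching C8 or C8a.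

Step 9
Reactants: 14 methyl (2S,3R)-3-hydroxy-2-(hydroxymethyl)-4-oxopentanoate
Product: 17 (3S,4R,5S)-5-acetyl-4-hydroxy-3-(hydroxymethyl)-5-methyloxolan-2-one, via open-chain adduct 15 (not isolated), via enol ether lactone 16 (not isolated)
Conditions: CH2=C(OEt)MgBr (3.5 equiv; from ethyl vinyl ether, t-BuLi, then MgBr2·OEt2), THF, −78 °C; then 1 M HCl, THF, 0 °C → rt
Reagents that add atoms: (1-ethoxyethenyl)magnesium bromide, C=C(OCC)[Mg]Br; water, O
Why: Acyl anion addition (metalated enol ether as acetyl anion equivalent) under Cram chelate control: magnesium bridges the C8 alkoxide and the ketone oxygen, so the reagent attacks anti to the branched C8a substituent and sets the quaternary carbinol C7 as S; aqueous acid then lactonises the tertiary hydroxyl onto the ester and hydrolyses the enol ether to the acetyl group.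

Step 10
Reactants: 17 (3S,4R,5S)-5-acetyl-4-hydroxy-3-(hydroxymethyl)-5-methyloxolan-2-one
Product: 19 (4S,5R,6S)-4,5-dihydroxy-6-(hydroxymethyl)-4-methyl-3-oxocyclohex-1-en-1-yl trifluoromethanesulfonate, via cyclohexane-1,3-dione 18 (not isolated)
Conditions: LiN(SiMe3)2 (3.3 equiv), THF, −78 → 0 °C; AcOH (2.3 equiv), −78 °C; PhNTf2 (1.2 equiv), → rt
Reagents that add atoms: N-phenylbis(trifluoromethanesulfonimide), O=S(=O)(N(c1ccccc1)S(=O)(=O)C(F)(F)F)C(F)(F)F
Why: Proposed new method: the kinetic lithium enolate of the acetyl group attacks the lactone carbonyl through a five-membered transition state (O-to-C acyl transfer of an alpha-acyloxy ketone, closest to the Baker–Venkataraman rearrangement and the Dieckmann condensation), the bridged tetrahedral intermediate collapses to the stabilised 1,3-dione enolate that is ring B, and PhNTf2 sulfonylates the less hindered oxygen remote from the quaternary carbon, as with 4,4-disubstituted cyclohexane-1,3-diones; no stereocentre is touched.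

Step 11
Reactants: 19 (4S,5R,6S)-4,5-dihydroxy-6-(hydroxymethyl)-4-methyl-3-oxocyclohex-1-en-1-yl trifluoromethanesulfonate; 9 (3E,5R,6S,7S)-5,7-dimethylnon-3-en-1-yne-5,6-diol
Product: 20 (4S,5R,6S)-3-[(3E,5R,6S,7S)-5,6-dihydroxy-5,7-dimethylnon-3-en-1-yn-1-yl]-5,6-dihydroxy-4-(hydroxymethyl)-6-methylcyclohex-2-en-1-one
Conditions: 9 (1.2 equiv), Pd(PPh3)4 (5 mol%), CuI (10 mol%), Et3N, THF, rt
Reagents that add atoms: none
Why: Sonogashira coupling: beta-triflyloxy enones undergo oxidative addition at room temperature and the terminal enyne couples through its copper acetylide with free hydroxyls tolerated; no stereocentre is involved.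

Step 12
Reactants: 20 (4S,5R,6S)-3-[(3E,5R,6S,7S)-5,6-dihydroxy-5,7-dimethylnon-3-en-1-yn-1-yl]-5,6-dihydroxy-4-(hydroxymethyl)-6-methylcyclohex-2-en-1-one
Product: 21 (7S,8R,8aS)-3-[(1E,3R,4S,5S)-3,4-dihydroxy-3,5-dimethylhept-1-en-1-yl]-7,8-dihydroxy-7-methyl-1,7,8,8a-tetrahydro-6H-isochromen-6-one
Conditions: Ph3PAuNTf2 (3 mol%), THF, rt
Reagents that add atoms: none
Why: Gold-catalysed 6-endo-dig hydroalkoxylation (cycloisomerisation): the primary hydroxyl attacks the activated alkyne at the carbon remote from the electron-poor enone and stabilised by the alkenyl group, as in 1H-isochromene synthesis from 2-alkynylbenzyl alcohols, and protodeauration gives the dienol ether of ring A under neutral conditions that leave C8a alone.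

**Compound list**

1 | L-isoleucine, (2S,3S)-2-amino-3-methylpentanoic acid | CC[C@H](C)[C@H](N)C(=O)O | starting material
2 | (2S,3S)-2-hydroxy-3-methylpentanoic acid | CC[C@H](C)[C@H](O)C(=O)O | intermediate
3 | (2S,3S)-2-hydroxy-N-methoxy-N,3-dimethylpentanamide | CC[C@H](C)[C@H](O)C(=O)N(C)OC | intermediate
4 | 1,4-bis(trimethylsilyl)buta-1,3-diyne | C[Si](C)(C)C#CC#C[Si](C)(C)C | starting material
5 | lithium 4-(trimethylsilyl)buta-1,3-diyn-1-ide | [Li]C#CC#C[Si](C)(C)C | intermediate
6 | (6S,7S)-6-hydroxy-7-methyl-1-(trimethylsilyl)nona-1,3-diyn-5-one | CC[C@H](C)[C@H](O)C(=O)C#CC#C[Si](C)(C)C | intermediate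
7 | (5R,6S,7S)-5,7-dimethyl-1-(trimethylsilyl)nona-1,3-diyne-5,6-diol | CC[C@H](C)[C@H](O)[C@](C)(O)C#CC#C[Si](C)(C)C | intermediate
8 | (3E,5R,6S,7S)-5,7-dimethyl-1-(trimethylsilyl)non-3-en-1-yne-5,6-diol | CC[C@H](C)[C@H](O)[C@](C)(O)/C=C/C#C[Si](C)(C)C | intermediate
9 | (3E,5R,6S,7S)-5,7-dimethylnon-3-en-1-yne-5,6-diol | CC[C@H](C)[C@H](O)[C@](C)(O)/C=C/C#C | intermediate
10 | dimethyl (2R)-2-hydroxybutanedioate (dimethyl D-malate) | COC(=O)[C@H](O)CC(=O)OC | starting material
11 | dimethyl (2R,3S)-2-hydroxy-3-(hydroxymethyl)butanedioate | COC(=O)[C@H](O)[C@@H](C(=O)OC)CO | intermediate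
12 | methyl (3S,4R)-4-hydroxy-5-oxooxolane-3-carboxylate | O=C1[C@H](O)[C@@H](C(=O)OC)CO1 | intermediate
13 | methyl (2S,3R)-3-hydroxy-2-(hydroxymethyl)-4-[methoxy(methyl)amino]-4-oxobutanoate | CON(C)C(=O)[C@H](O)[C@@H](C(=O)OC)CO | intermediate
14 | methyl (2S,3R)-3-hydroxy-2-(hydroxymethyl)-4-oxopentanoate | CC(=O)[C@H](O)[C@@H](C(=O)OC)CO | intermediate
15 | methyl (2S,3R,4S)-5-ethoxy-3,4-dihydroxy-2-(hydroxymethyl)-4-methylhex-5-enoate | C=C(OCC)[C@@](C)(O)[C@H](O)[C@@H](C(=O)OC)CO | intermediate
16 | (3S,4R,5S)-5-(1-ethoxyethenyl)-4-hydroxy-3-(hydroxymethyl)-5-methyloxolan-2-one | C=C(OCC)[C@@]1(C)OC(=O)[C@@H](CO)[C@H]1O | intermediate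
17 | (3S,4R,5S)-5-acetyl-4-hydroxy-3-(hydroxymethyl)-5-methyloxolan-2-one | CC(=O)[C@@]1(C)OC(=O)[C@@H](CO)[C@H]1O | intermediate
18 | (4S,5R,6S)-5,6-dihydroxy-4-(hydroxymethyl)-6-methylcyclohexane-1,3-dione | O=C1CC(=O)[C@@](C)(O)[C@H](O)[C@@H]1CO | intermediate
19 | (4S,5R,6S)-4,5-dihydroxy-6-(hydroxymethyl)-4-methyl-3-oxocyclohex-1-en-1-yl trifluoromethanesulfonate | FC(F)(F)S(=O)(=O)OC1=CC(=O)[C@@](C)(O)[C@H](O)[C@@H]1CO | intermediate
20 | (4S,5R,6S)-3-[(3E,5R,6S,7S)-5,6-dihydroxy-5,7-dimethylnon-3-en-1-yn-1-yl]-5,6-dihydroxy-4-(hydroxymethyl)-6-methylcyclohex-2-en-1-one | CC[C@H](C)[C@H](O)[C@](C)(O)/C=C/C#CC1=CC(=O)[C@@](C)(O)[C@H](O)[C@@H]1CO | intermediate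
21 | (7S,8R,8aS)-3-[(1E,3R,4S,5S)-3,4-dihydroxy-3,5-dimethylhept-1-en-1-yl]-7,8-dihydroxy-7-methyl-1,7,8,8a-tetrahydro-6H-isochromen-6-one | CC[C@H](C)[C@H](O)[C@](C)(O)/C=C/C1=CC2=CC(=O)[C@@](C)(O)[C@H](O)[C@@H]2CO1 | target

**Step count and risks**

Total step count: 12. Longest linear sequence: 7 steps (10 → 21 through steps 6–12; the branch from 1 is equally long through steps 1–5, 11 and 12).

Steps most likely to fail:

Step 9. The polar organometallic meets an unprotected keto diol ester, so enolisation, attack on the ester or loss of chelate control could lower yield or the ratio at C7. The fallback sets out from 14 and comes back at 17. Ethynylmagnesium bromide (a less basic nucleophile that follows the same chelate model) is added to 14 at −78 °C and the adduct is lactonised with catalytic TsOH to (3S,4R,5R)-5-ethynyl-4-hydroxy-3-(hydroxymethyl)-5-methyloxolan-2-one F1 (same spatial arrangement at the quaternary carbon; the descriptor changes only through priorities). Hg(OTf)2-catalysed Markovnikov hydration of the terminal alkyne in aqueous MeCN, helped by the neighbouring acyloxy group, then gives 17.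

Step 10. The acyl transfer runs on a trianion through a strained bridged intermediate, the triflation must pick one of two enolate oxygens, and C8a sits next to a carbonyl throughout. The fallback sets out from 16 (isolated by leaving out the acid treatment that ends step 9) and comes back at 20. TESCl and imidazole give (3S,4R,5S)-5-(1-ethoxyethenyl)-5-methyl-4-[(triethylsilyl)oxy]-3-{[(triethylsilyl)oxy]methyl}oxolan-2-one F2. The trilithio derivative of 9 (n-BuLi, 3 equiv) opens this lactone at −78 °C, and an oxalic acid work-up unmasks the acetyl group to give (3S,4R,5S,9E,11R,12S,13S)-3,11,12-trihydroxy-3,11,13-trimethyl-4-[(triethylsilyl)oxy]-5-{[(triethylsilyl)oxy]methyl}pentadec-9-en-7-yne-2,6-dione F3 (in equilibrium with its lactol). Intramolecular aldol condensation of the methyl ketone onto the ynone carbonyl (LiN(SiMe3)2, −78 °C, then DBU) closes ring B with the alkyne already in place, giving (4S,5R,6S)-3-[(3E,5R,6S,7S)-5,6-dihydroxy-5,7-dimethylnon-3-en-1-yn-1-yl]-6-hydroxy-6-methyl-5-[(triethylsilyl)oxy]-4-{[(triethylsilyl)oxy]methyl}cyclohex-2-en-1-one F4. HF·pyridine then removes both silyl groups to give 20.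

Step 12. The hydroxyl can close 5-exo instead of 6-endo, and the cationic catalyst may ionise the tertiary allylic alcohol. The fallback sets out from 20 and comes back at 21. Diethylamine adds to the enynone in a 1,6-sense (intermolecular, so only the alkyne carbon conjugated to the carbonyl is attacked) to give the dienaminone (4S,5R,6S)-3-[(3E,5R,6S,7S)-2-(diethylamino)-5,6-dihydroxy-5,7-dimethylnona-1,3-dien-1-yl]-5,6-dihydroxy-4-(hydroxymethyl)-6-methylcyclohex-2-en-1-one F5. Pyridinium tosylate in THF then lets the primary hydroxyl add to the vinylogous iminium carbon (6-exo) and expel the amine, giving 21 with the oxygen at C3 by construction.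

**Further compounds**

F1 | step 9 | (3S,4R,5R)-5-ethynyl-4-hydroxy-3-(hydroxymethyl)-5-methyloxolan-2-one | C#C[C@@]1(C)OC(=O)[C@@H](CO)[C@H]1O
F2 | step 10 | (3S,4R,5S)-5-(1-ethoxyethenyl)-5-methyl-4-[(triethylsilyl)oxy]-3-{[(triethylsilyl)oxy]methyl}oxolan-2-one | C=C(OCC)[C@@]1(C)OC(=O)[C@@H](CO[Si](CC)(CC)CC)[C@H]1O[Si](CC)(CC)CC
F3 | step 10 | (3S,4R,5S,9E,11R,12S,13S)-3,11,12-trihydroxy-3,11,13-trimethyl-4-[(triethylsilyl)oxy]-5-{[(triethylsilyl)oxy]methyl}pentadec-9-en-7-yne-2,6-dione | CC[C@H](C)[C@H](O)[C@](C)(O)/C=C/C#CC(=O)[C@@H](CO[Si](CC)(CC)CC)[C@@H](O[Si](CC)(CC)CC)[C@](C)(O)C(C)=O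
F4 | step 10 | (4S,5R,6S)-3-[(3E,5R,6S,7S)-5,6-dihydroxy-5,7-dimethylnon-3-en-1-yn-1-yl]-6-hydroxy-6-methyl-5-[(triethylsilyl)oxy]-4-{[(triethylsilyl)oxy]methyl}cyclohex-2-en-1-one | CC[C@H](C)[C@H](O)[C@](C)(O)/C=C/C#CC1=CC(=O)[C@@](C)(O)[C@H](O[Si](CC)(CC)CC)[C@@H]1CO[Si](CC)(CC)CC
F5 | step 12 | (4S,5R,6S)-3-[(3E,5R,6S,7S)-2-(diethylamino)-5,6-dihydroxy-5,7-dimethylnona-1,3-dien-1-yl]-5,6-dihydroxy-4-(hydroxymethyl)-6-methylcyclohex-2-en-1-one | CC[C@H](C)[C@H](O)[C@](C)(O)/C=C/C(=CC1=CC(=O)[C@@](C)(O)[C@H](O)[C@@H]1CO)N(CC)CC
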